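(The data were generated by integration with made-up constants, noise included.)

in all of them: partner 1.05 M; free catalyst 2.1 mM; stray impurity 0.58 mM

| charge | substrate | protic impurity | remark |
|---|---|---|---|
| Tuesday's | 1 M | 0.75 M | run made earlier |
| Sunday's | 2.2 M | 0.75 M | run made earlier |
| Thursday's | 1.5 M | 1.1 M | run made earlier |
| flask | 1.5 M | 0.750 M |  |

| run | time / min | product / % | substrate / % |
|---|---|---|---|
| Tuesday's | 1.50 | 7.8 | 92.7 |
| Tuesday's | 3.00 | 12.5 | 89.4 |
| Tuesday's | 6.00 | 23.2 | 76.8 |
| Tuesday's | 10.0 | 32.6 | 64.9 |
| Tuesday's | 20.0 | 41.4 | 58.4 |
| Sunday's | 1.50 | 5.4 | 94.5 |
| Sunday's | 3.00 | 11.7 | 90.1 |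
| Sunday's | 6.00 | 16.0 | 83.1 |
| Sunday's | 10.0 | 20.4 | 78.3 |
| Sunday's | 20.0 | 21.4 | 77.1 |
| Thursday's | 1.50 | 6.3 | 92.1 |
| Thursday's | 3.00 | 9.1 | 89.9 |
| Thursday's | 6.00 | 18.6 | 80.8 |
| Thursday's | 10.0 | 23.5 | 78.3 |
| Thursday's | 20.0 | 22.1 | 79.6 |

(readings scatter by 1 percentage point)

* apparent order in free catalyst when 5.0 % of the substrate are converted (percent change of the rate of making product for one percent more free catalyst charged)
* apparent order in partner when 5.0 % of the substrate are converted (percent change of the rate of making product for one percent more partner charged)

- the analysis behind the earlier runs scatters by 1 percentage point, standard deviation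
- no earlier run changes the charge of free catalyst; that part of a forecast is a guess
- no earlier run changes the charge of partner; that part of a forecast is a guess

Product opened the meeting: after 20.0 min it stood at 41.4 % of the substrate charged in Tuesday's run, 21.4 % in Sunday's and 22.1 % in Thursday's, and the members noted that none of these runs changed the charge of free catalyst or of partner, so both questions had to be argued from the charges and not from a comparison of runs.

One member proposed setting the stray impurity against the catalyst. The flask holds 0.58 mM of the one and 2.1 mM of the other, so if each stray molecule removes one catalyst molecule for good, the fraction of the catalyst charged that stays in use, the working share 0.724, is the number to carry. One percent more catalyst charged leaves the stray impurity as it was, so if the rate follows the working catalyst, the order in free catalyst is one over the working share, 1.38. That member offered no figure for partner.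

The forecast, made by a colleague from the same runs, gave 1.3 for free catalyst and 1.18 for partner, holding that “Stray impurity may titrate some catalyst”, and its catalyst figure stands a little below the member's 1.38.

The flask gives 1.4 for free catalyst, within the margin of the forecast, and 0.19 for partner, well below the forecast's figure.

    substrate + free catalyst → catalyst intermediate A (k = 0.610 /M/s)
    partner + catalyst intermediate A → catalyst intermediate B (k = 6.00 /M/s)
    catalyst intermediate B ⇌ by-product + catalyst intermediate C (K = 0.680 M, k = 69.0 /s)
    catalyst intermediate C → catalyst intermediate D (k = 70.0 /s)
    catalyst intermediate D → free catalyst + product (k = 6.30 /s)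
    partner + protic impurity → quenched reagent (k = 0.00800 /M/s)
    free catalyst + stray impurity → spent catalyst (k = 72.0 /M/s)

In the flask, substrate at the start uses free catalyst 22 times as fast as stray impurity does, yet by 2.00 min the stray impurity stands at 0 % of its charge and spent catalyst at 27.6 % of the catalyst charged, the complement of the working share 0.724. Taking that path away lowers the order in free catalyst from 1.4 to 1.0. One over the working share, 1.38, also serves as the rate factor for that second flask without the path, which at 5.0 % conversion makes product 1.39 times as fast.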